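## Retrosynthetic overview

1. Feature: C6 is an allylic carbinol carbon bonded to C5 of the C4=C5 alkene and to C7, and O6 lies five atoms from the C12 carbonyl (O6–C6–C7–C11–C12). Making C5–C6 from a C6 aldehyde therefore closes the ten-membered ring C1–C10 and releases the alkoxide that closes the lactone ring.
2. Key disconnection: C5–C6 (alkenyl iodide plus aldehyde, CrCl2/NiCl2) and O6–C12 in one operation, carbocycle first and lactone second; C14 oxidation and desilylation follow.
3. Precursor 23: C7–C8 by a thiazolidinethione syn-aldol of an itaconate half ester with C8 aldehyde 15; C6 arrives as the acyl carbon and is released as the aldehyde by i-Bu2AlH. A 2-(alkoxycarbonyl)allylation with a (Z)-bromomethyl enoate was not used because it would give the C7 epimer.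
4. Aldehyde 15: C9–C10 by alkenylchromium addition of (Z)-2-iodoallylic alcohol 9 to (R)-glyceraldehyde acetonide, with C8 unmasked by glycol cleavage; C1=C10 by an iodo-Wittig reaction; C4=C5–I by anti-carbomagnesiation of 1 and iododesilylation.
5. O9/O14 are carried as a di-tert-butylsilylene, which survives the acid that cleaves the terminal acetonide; O15 is a triisopropylsilyl ether.

Key step: step 16

Remark: germacrane numbering (C1–C15) is used for all intermediates, and aldehydes 15 and 23 are assumed to be taken on crude, without chromatography or storage.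

## Route

Step 1
Reactants: 1 3-(trimethylsilyl)prop-2-yn-1-ol
Product: 3 (E)-2-[(trimethylsilyl)methylidene]pent-4-en-1-ol, via alkenylmagnesium chelate 2 (not isolated)
Conditions: CH2=CHCH2MgBr (3 equiv), Et2O, 0 °C to reflux; aq. NH4Cl
Reagents that add atoms: allylmagnesium bromide, C=CC[Mg]Br
Why: Hydroxyl-directed anti-carbomagnesiation of a propargylic alcohol: the magnesium alkoxide delivers the allyl group to C4 while magnesium ends on the silylated carbon C5 inside a five-membered chelate, so protonation leaves the silyl group cis to the new C3 chain.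

Step 2
Reactants: 3 (E)-2-[(trimethylsilyl)methylidene]pent-4-en-1-ol
Product: 4 triisopropylsilyl ether of 3
Conditions: TIPSCl, imidazole, DMF, rt
Reagents that add atoms: chlorotri(propan-2-yl)silane, CC(C)[Si](Cl)(C(C)C)C(C)C
Why: Imidazole-promoted silyl ether formation on the primary allylic alcohol O15; no stereocentre is involved.

Step 3
Reactants: 4 triisopropylsilyl ether of 3
Product: 6 (E)-4-[(triisopropylsilyloxy)methyl]-5-(trimethylsilyl)pent-4-en-1-ol, via B-alkyl-9-BBN adduct 5 (not isolated)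
Conditions: 9-BBN, THF, 0 °C to rt; then NaOH, H2O2, 0 °C
Reagents that add atoms: hydrogen peroxide, OO
Why: Hydroboration–oxidation: the bulky borane adds anti-Markovnikov to the monosubstituted terminal alkene only, leaves the hindered alkenylsilane, and alkaline peroxide turns the C–B bond into C1–OH.

Step 4
Reactants: 6 (E)-4-[(triisopropylsilyloxy)methyl]-5-(trimethylsilyl)pent-4-en-1-ol
Product: 7 (E)-4-[(triisopropylsilyloxy)methyl]-5-(trimethylsilyl)pent-4-enal
Conditions: Dess–Martin periodinane, CH2Cl2, 0 °C to rt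
Reagents that add atoms: none
Why: Dess–Martin oxidation of a primary alcohol to the C1 aldehyde under non-basic conditions that leave the silyl ether and the alkenylsilane untouched.

Step 5
Reactants: 7 (E)-4-[(triisopropylsilyloxy)methyl]-5-(trimethylsilyl)pent-4-enal
Product: 8 methyl (2Z,6E)-2-iodo-6-[(triisopropylsilyloxy)methyl]-7-(trimethylsilyl)hepta-2,6-dienoate
Conditions: Ph3P=CHCO2Me, NIS, CH2Cl2, −20 °C; then 7, −20 °C to rt
Reagents that add atoms: methyl (triphenylphosphoranylidene)acetate, COC(=O)C=P(c1ccccc1)(c1ccccc1)c1ccccc1; N-iodosuccinimide, O=C1CCC(=O)N1I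
Why: Wittig olefination with an ester-stabilised α-iodo ylide made in the flask by iodination of the ylide: the stabilised ylide places the ester (C14) trans to the C2 chain, so the (Z)-α-iodoenoate with iodine on C10 cis to C2 should predominate.

Step 6
Reactants: 8 methyl (2Z,6E)-2-iodo-6-[(triisopropylsilyloxy)methyl]-7-(trimethylsilyl)hepta-2,6-dienoate
Product: 9 (2Z,6E)-2-iodo-6-[(triisopropylsilyloxy)methyl]-7-(trimethylsilyl)hepta-2,6-dien-1-ol
Conditions: i-Bu2AlH (2.5 equiv), CH2Cl2, −78 °C; Rochelle salt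
Reagents that add atoms: none
Why: 1,2-Reduction of the enoate by two hydride transfers at low temperature gives the C14 allylic alcohol without touching the alkenyl iodide or the alkene geometry.

Step 7
Reactants: 9 (2Z,6E)-2-iodo-6-[(triisopropylsilyloxy)methyl]-7-(trimethylsilyl)hepta-2,6-dien-1-ol; 10 (R)-glyceraldehyde acetonide
Product: 11 (1S,2Z,6E)-1-[(4R)-2,2-dimethyl-1,3-dioxolan-4-yl]-2-(hydroxymethyl)-6-[(triisopropylsilyloxy)methyl]-7-(trimethylsilyl)hepta-2,6-dien-1-ol
Conditions: CrCl2 (5 equiv), NiCl2 (2 mol %), DMSO, rt; 10 (2.5 equiv)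
Reagents that add atoms: none
Why: Nozaki–Hiyama–Kishi coupling: the alkenylchromium formed at C10 with retention of geometry adds to the aldehyde anti to the α-C–O bond (Felkin–Anh), which should make the anti (9S) carbinol the main product, the minor C9 epimer being removed by chromatography; the alkenylsilane and the free hydroxyl are tolerated.

Step 8
Reactants: 11 diol from step 7
Product: 12 O9/O14 di-tert-butylsilylene of 11
Conditions: t-Bu2Si(OTf)2, 2,6-lutidine, CH2Cl2, 0 °C
Reagents that add atoms: di-tert-butylsilyl bis(trifluoromethanesulfonate), CC(C)(C)[Si](OS(=O)(=O)C(F)(F)F)(OS(=O)(=O)C(F)(F)F)C(C)(C)C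
Why: Silylene acetal formation: the bis-triflate bridges the 1,3-diol O9/O14 as a six-membered dioxasilinane that, unlike an acetonide, is stable to the acid used in the next two steps.

Step 9
Reactants: 12 O9/O14 di-tert-butylsilylene of 11
Product: 13 C5 alkenyl iodide (iodine in place of the trimethylsilyl group with the same geometry)
Conditions: NIS (1.3 equiv), (CF3)2CHOH, 0 °C
Reagents that add atoms: N-iodosuccinimide, O=C1CCC(=O)N1I
Why: Electrophilic ipso-iododesilylation: iodonium attack at C5 gives a tertiary β-silyl cation that loses silicon with retention in hexafluoroisopropanol, so iodine stays cis to C3 and trans to C15.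

Step 10
Reactants: 13 C5 alkenyl iodide
Product: 15 (4S,5Z)-2,2-di-tert-butyl-5-[(4E)-5-iodo-4-{[(triisopropylsilyl)oxy]methyl}pent-4-en-1-ylidene]-1,3,2-dioxasilinane-4-carbaldehyde (C8 aldehyde), via terminal 1,2-diol 14 (not isolated)
Conditions: H5IO6 (1.5 equiv), EtOAc, 0 °C to rt
Reagents that add atoms: none
Why: Periodic acid hydrolyses the terminal acetonide and cleaves the 1,2-diol so formed (Malaprade glycol cleavage), which deletes the auxiliary stereocentre and leaves C8 as the aldehyde next to the intact C9 centre.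

Step 11
Reactants: 16 dimethyl itaconate
Product: 17 3-(methoxycarbonyl)but-3-enoic acid
Conditions: LiOH (1.0 equiv), THF/H2O, 0 °C; then 1 M HCl
Reagents that add atoms: lithium hydroxide, [Li+].[OH-]
Why: Saponification with one equivalent of hydroxide takes the saturated, unhindered ester in preference to the conjugated α-branched one.

Step 12
Reactants: 17 3-(methoxycarbonyl)but-3-enoic acid; 18 (4R)-4-benzyl-1,3-thiazolidine-2-thione
Product: 19 methyl 4-[(4R)-4-benzyl-2-sulfanylidene-1,3-thiazolidin-3-yl]-2-methylidene-4-oxobutanoate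
Conditions: DCC, DMAP (cat.), CH2Cl2, 0 °C
Reagents that add atoms: none
Why: Carbodiimide coupling (Steglich-type N-acylation) of the acid to the thiazolidinethione nitrogen under conditions mild enough to keep the exocyclic alkene out of conjugation.

Step 13
Reactants: 15 C8 aldehyde; 19 itaconyl thiazolidinethione
Product: 20 syn-aldol adduct (7R,8R,9S) with C6 as the thioimide carbonyl and C8–OH free
Conditions: 19 (1.5 equiv), TiCl4 (1.05 equiv), i-Pr2NEt (1.1 equiv), N-methylpyrrolidone (1.1 equiv), CH2Cl2, 0 to −78 °C; then 15, −78 °C; aq. NH4Cl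
Reagents that add atoms: none
Why: Crimmins titanium-enolate aldol: the (Z)-chlorotitanium enolate adds through a non-chelated chair transition state, the (R)-benzyl auxiliary fixes the enolate face and so C7 and C8 as the 7,8-syn pair (acrylate and O8 syn along C6–C9), and this sense coincides with the Cornforth/Felkin preference of the α-silyloxy aldehyde for the 8,9-anti product.

Step 14
Reactants: 20 syn-aldol adduct; 21 (S)-2-methylbutanoic acid
Product: 22 C8 (S)-2-methylbutanoate of 20
Conditions: 21, DCC, DMAP (0.1 equiv), CH2Cl2, −10 to 0 °C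
Reagents that add atoms: none
Why: Steglich esterification of the secondary alcohol at low temperature; the configurations at C8 and at the acid α-carbon are not touched.

Step 15
Reactants: 22 C8 (S)-2-methylbutanoate of 20
Product: 23 C6 aldehyde (7R,8R,9S) carrying the C7 acrylate unit, the C8 ester and the C5 alkenyl iodide
Conditions: i-Bu2AlH (1.2 equiv), CH2Cl2, −78 °C; Rochelle salt, pH 7
Reagents that add atoms: none
Why: Partial reduction of an N-acylthiazolidinethione: the thioimide reacts faster than the conjugated methyl ester and the hindered 2-methylbutanoate and gives a tetrahedral aluminium adduct that is stable at −78 °C and releases the aldehyde only on neutral work-up.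

Step 16
Reactants: 23 C6 aldehyde
Product: 25 bicyclic lactone (6R,7S,8R,9S) with O9/O14 as the silylene and O15 as the silyl ether, via ring-closed C6 carbinol ester 24 (not isolated)
Conditions: CrCl2 (10 equiv), NiCl2 (0.1 equiv), degassed DMSO, 0.002 M (syringe pump), rt; aq. NH4Cl
Reagents that add atoms: none
Why: Zerovalent nickel, formed from NiCl2 by divalent chromium, inserts into the C5–I bond and passes the alkenyl group with retention of geometry to trivalent chromium, and the alkenylchromium adds to the C6 aldehyde and to no ester, as in known Nozaki–Hiyama–Kishi ring closures of iodoalkenyl aldehydes. This 10-exo-trig attack of C5 on the C6 carbonyl closes the ring C1–C10, and the chromium alkoxide on O6 then attacks the C12 methyl ester in a 5-exo-trig closure and expels methoxide, as the chromium alkoxides of γ-hydroxy α-methylene esters do in chromium-mediated 2-(alkoxycarbonyl)allylations. The new stereocentre C6 (R) is set by C7: in the ring-forming transition state the ring chain through C8 lies anti to the incoming C5, the acrylate takes the inside position and H7 the outside one (Felkin–Anh), so H6 and H7 end up trans on the lactone, while the retained (E)-iodide geometry fixes the ring-cis C4=C5 bond. The step needs this facial selectivity, addition to the aldehyde only, and ring closure over oligomerisation: the first rests on the C7 centre and on the dioxasilinane ring that holds C8–C10 rigid, the second on the inertness of alkenylchromium towards esters and acrylates, the third on high dilution. The medium is neutral, so the C7 centre, which is epimerisable and β to the C8 acyloxy group, is not put at risk before the ring closes.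

Step 17
Reactants: 25 bicyclic lactone
Product: 26 9,14-diol with O15 still silylated
Conditions: HF·pyridine, pyridine, THF, 0 °C
Reagents that add atoms: none
Why: Fluoride cleavage of the dioxasilinane by buffered HF·pyridine is much faster than that of the primary triisopropylsilyl ether and frees O9–H and O14–H.

Step 18
Reactants: 26 9,14-diol
Product: 27 C14 enal with C9–OH free and O15 silylated
Conditions: TEMPO (0.2 equiv), PhI(OAc)2 (1.2 equiv), CH2Cl2, rt
Reagents that add atoms: none
Why: TEMPO-catalysed oxoammonium oxidation takes the primary allylic alcohol C14 and not the hindered secondary C9 alcohol, and stops at the enal.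

Step 19
Reactants: 27 C14 enal
Product: 28 CNP0331447.11
Conditions: HF·pyridine, THF, 0 °C to rt
Reagents that add atoms: none
Why: Acidic fluoride desilylation removes the triisopropylsilyl ether without touching the enal, the ester or the α-methylene lactone.

## Compound list

1 | 3-(trimethylsilyl)prop-2-yn-1-ol | C[Si](C)(C)C#CCO | starting material
2 | cyclic alkenylmagnesium alkoxide (1-oxa-2-magnesacyclopent-3-ene, 3-trimethylsilyl, 4-allyl) | C=CCC1=C([Si](C)(C)C)[Mg]OC1 | intermediate
3 | (E)-2-[(trimethylsilyl)methylidene]pent-4-en-1-ol (silyl group cis to the allyl group) | C=CC/C(CO)=C\[Si](C)(C)C | intermediate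
4 | (E)-triisopropyl({2-[(trimethylsilyl)methylidene]pent-4-en-1-yl}oxy)silane | C=CC/C(CO[Si](C(C)C)(C(C)C)C(C)C)=C\[Si](C)(C)C | intermediate
5 | B-alkyl-9-borabicyclo[3.3.1]nonane from 4 (boron on C1) | B1(CCC/C(CO[Si](C(C)C)(C(C)C)C(C)C)=C\[Si](C)(C)C)C2CCCC1CCC2 | intermediate
6 | (E)-4-{[(triisopropylsilyl)oxy]methyl}-5-(trimethylsilyl)pent-4-en-1-ol | OCCC/C(CO[Si](C(C)C)(C(C)C)C(C)C)=C\[Si](C)(C)C | intermediate
7 | (E)-4-{[(triisopropylsilyl)oxy]methyl}-5-(trimethylsilyl)pent-4-enal | O=CCC/C(CO[Si](C(C)C)(C(C)C)C(C)C)=C\[Si](C)(C)C | intermediate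
8 | methyl (2Z,6E)-2-iodo-6-{[(triisopropylsilyl)oxy]methyl}-7-(trimethylsilyl)hepta-2,6-dienoate | COC(=O)/C(I)=C/CC/C(CO[Si](C(C)C)(C(C)C)C(C)C)=C\[Si](C)(C)C | intermediate
9 | (2Z,6E)-2-iodo-6-{[(triisopropylsilyl)oxy]methyl}-7-(trimethylsilyl)hepta-2,6-dien-1-ol | OC/C(I)=C/CC/C(CO[Si](C(C)C)(C(C)C)C(C)C)=C\[Si](C)(C)C | intermediate
10 | (R)-2,2-dimethyl-1,3-dioxolane-4-carbaldehyde ((R)-glyceraldehyde acetonide) | O=C[C@H]1COC(C)(C)O1 | starting material
11 | (1S,2Z,6E)-1-[(4R)-2,2-dimethyl-1,3-dioxolan-4-yl]-2-(hydroxymethyl)-6-{[(triisopropylsilyl)oxy]methyl}-7-(trimethylsilyl)hepta-2,6-dien-1-ol (9S) | O[C@@H](/C(CO)=C\CC/C(CO[Si](C(C)C)(C(C)C)C(C)C)=C\[Si](C)(C)C)[C@H]1COC(C)(C)O1 | intermediate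
12 | (4S,5Z)-2,2-di-tert-butyl-4-[(4R)-2,2-dimethyl-1,3-dioxolan-4-yl]-5-[(4E)-4-{[(triisopropylsilyl)oxy]methyl}-5-(trimethylsilyl)pent-4-en-1-ylidene]-1,3,2-dioxasilinane | CC1(C)OC[C@@H](O1)[C@H]2O[Si](C(C)(C)C)(C(C)(C)C)OC/C2=C/CC/C(CO[Si](C(C)C)(C(C)C)C(C)C)=C\[Si](C)(C)C | intermediate
13 | (4S,5Z)-2,2-di-tert-butyl-4-[(4R)-2,2-dimethyl-1,3-dioxolan-4-yl]-5-[(4E)-5-iodo-4-{[(triisopropylsilyl)oxy]methyl}pent-4-en-1-ylidene]-1,3,2-dioxasilinane | CC1(C)OC[C@@H](O1)[C@H]2O[Si](C(C)(C)C)(C(C)(C)C)OC/C2=C/CC/C(CO[Si](C(C)C)(C(C)C)C(C)C)=C\I | intermediate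
14 | (1R)-1-[(4S,5Z)-2,2-di-tert-butyl-5-{(4E)-5-iodo-4-[(triisopropylsilyloxy)methyl]pent-4-en-1-ylidene}-1,3,2-dioxasilinan-4-yl]ethane-1,2-diol | OC[C@@H](O)[C@H]1O[Si](C(C)(C)C)(C(C)(C)C)OC/C1=C/CC/C(CO[Si](C(C)C)(C(C)C)C(C)C)=C\I | intermediate
15 | (4S,5Z)-2,2-di-tert-butyl-5-[(4E)-5-iodo-4-{[(triisopropylsilyl)oxy]methyl}pent-4-en-1-ylidene]-1,3,2-dioxasilinane-4-carbaldehyde (C8 aldehyde, 9S) | O=C[C@H]1O[Si](C(C)(C)C)(C(C)(C)C)OC/C1=C/CC/C(CO[Si](C(C)C)(C(C)C)C(C)C)=C\I | intermediate
16 | dimethyl 2-methylidenebutanedioate (dimethyl itaconate) | COC(=O)CC(=C)C(=O)OC | starting material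
17 | 3-(methoxycarbonyl)but-3-enoic acid | OC(=O)CC(=C)C(=O)OC | intermediate
18 | (4R)-4-benzyl-1,3-thiazolidine-2-thione | S=C1N[C@H](Cc2ccccc2)CS1 | starting material
19 | methyl 4-[(4R)-4-benzyl-2-sulfanylidene-1,3-thiazolidin-3-yl]-2-methylidene-4-oxobutanoate | C=C(CC(=O)N1[C@H](Cc2ccccc2)CSC1=S)C(=O)OC | intermediate
20 | methyl (3R,4R)-3-{[(4R)-4-benzyl-2-sulfanylidene-1,3-thiazolidin-3-yl]carbonyl}-4-hydroxy-2-methylidene-4-[(4S,5Z)-2,2-di-tert-butyl-5-{(4E)-5-iodo-4-[(triisopropylsilyloxy)methyl]pent-4-en-1-ylidene}-1,3,2-dioxasilinan-4-yl]butanoate (7R,8R,9S) | S=C1SC[C@@H](Cc2ccccc2)N1C(=O)[C@H](C(=C)C(=O)OC)[C@@H](O)[C@H]3O[Si](C(C)(C)C)(C(C)(C)C)OC/C3=C/CC/C(CO[Si](C(C)C)(C(C)C)C(C)C)=C\I | intermediate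
21 | (2S)-2-methylbutanoic acid | CC[C@H](C)C(=O)O | starting material
22 | C8 (2S)-2-methylbutanoate of 20 (7R,8R,9S) | S=C1SC[C@@H](Cc2ccccc2)N1C(=O)[C@H](C(=C)C(=O)OC)[C@@H](OC(=O)[C@@H](C)CC)[C@H]3O[Si](C(C)(C)C)(C(C)(C)C)OC/C3=C/CC/C(CO[Si](C(C)C)(C(C)C)C(C)C)=C\I | intermediate
23 | methyl (3R,4R)-3-formyl-2-methylidene-4-{[(2S)-2-methylbutanoyl]oxy}-4-[(4S,5Z)-2,2-di-tert-butyl-5-{(4E)-5-iodo-4-[(triisopropylsilyloxy)methyl]pent-4-en-1-ylidene}-1,3,2-dioxasilinan-4-yl]butanoate (open-chain C6 aldehyde, 7R,8R,9S) | O=C[C@H](C(=C)C(=O)OC)[C@@H](OC(=O)[C@@H](C)CC)[C@H]1O[Si](C(C)(C)C)(C(C)(C)C)OC/C1=C/CC/C(CO[Si](C(C)C)(C(C)C)C(C)C)=C\I | intermediate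
24 | ten-membered (6R,7S,8R,9S) C6 carbinol with the C12 methyl ester intact (chromium alkoxide in the flask, drawn as the alcohol); both ring double bonds ring-cis | C=C(C(=O)OC)[C@H]1[C@H](O)/C=C(/CO[Si](C(C)C)(C(C)C)C(C)C)CC/C=C2/CO[Si](C(C)(C)C)(C(C)(C)C)O[C@@H]2[C@@H]1OC(=O)[C@@H](C)CC | intermediate
25 | (6R,7S,8R,9S)-germacra-1(10),4,11(13)-trien-12,6-olide with both ring double bonds ring-cis, 8-O-[(2S)-2-methylbutanoyl], O9/O14 di-tert-butylsilylene, O15 triisopropylsilyl | C=C1C(=O)O[C@@H]2/C=C(/CO[Si](C(C)C)(C(C)C)C(C)C)CC/C=C3/CO[Si](C(C)(C)C)(C(C)(C)C)O[C@@H]3[C@H](OC(=O)[C@@H](C)CC)[C@@H]12 | intermediate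
26 | 9,14-diol of 25 (O15 triisopropylsilyl) | C=C1C(=O)O[C@@H]2/C=C(/CO[Si](C(C)C)(C(C)C)C(C)C)CC/C=C(/CO)[C@H](O)[C@H](OC(=O)[C@@H](C)CC)[C@@H]12 | intermediate
27 | 14-al of 26 (C9–OH free, O15 triisopropylsilyl) | C=C1C(=O)O[C@@H]2/C=C(/CO[Si](C(C)C)(C(C)C)C(C)C)CC/C=C(/C=O)[C@H](O)[C@H](OC(=O)[C@@H](C)CC)[C@@H]12 | intermediate
28 | CNP0331447.11, (6R,7S,8R,9S)-9,15-dihydroxy-14-oxo-germacra-1(10),4,11(13)-trien-12,6-olide 8-[(2S)-2-methylbutanoate], both ring double bonds ring-cis | C=C1C(=O)O[C@@H]2/C=C(/CO)CC/C=C(/C=O)[C@H](O)[C@H](OC(=O)[C@@H](C)CC)[C@@H]12 | target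

## Step count and risks

Total step count: 19. Longest linear sequence: 17 steps (steps 1–10 and 13–19).

Steps most likely to fail:

1. Step 16. The alkenylchromium may attack the other face of the C6 aldehyde, or the aldehyde may epimerise at C7 or lose the C8 acyloxy group before the ring closes, or chains may oligomerise. Fallback, from 23 back to 25: C6 would be set by inversion instead of by the addition. The ring closure of 23 would be run at 0 °C and quenched before lactonisation, which should give the 6-epi (6S) ring-closed hydroxy methyl ester F1. Its methyl ester would be cleaved with Me3SnOH (1,2-dichloroethane, 60 °C), which spares the hindered 2-methylbutanoate, to give the 6-epi hydroxy acid F2. A Mitsunobu lactonisation (PPh3, diisopropyl azodicarboxylate, THF) would then close the lactone with inversion at C6 and give 25.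

2. Step 15. Hydride may also reach the two esters, and the aldehyde may epimerise or eliminate during release from the aluminium adduct. Fallback, from 22 back to 23: the thioimide would be reduced fully with NaBH4 (THF/H2O, 0 °C), which leaves both esters, to the C6 primary alcohol F3. Because this γ-hydroxy ester can lactonise, F3 would be oxidised at once with Dess–Martin periodinane and NaHCO3 in CH2Cl2 to 23.

3. Step 13. The acrylate-bearing thioimide may not enolise cleanly at C7 (drift of the alkene into conjugation, or reaction at C13), and the titanium aldolate may lactonise onto C12. Fallback, from 15 back to 23: C7–C8 would be made by a stereospecific allylboration with C6 carried as a protected alcohol. 4-Methoxybenzyl propargyl ether would be converted with n-BuLi and ClCO2Me into methyl 4-[(4-methoxybenzyl)oxy]but-2-ynoate F4. Syn-hydroalumination of F4 (i-Bu2AlH, HMPA, THF, 0 °C) and alkylation of the alkenylalane with ICH2B(pin) would give the (Z)-2-(methoxycarbonyl)allylboronate F5, in which the CH2O(4-methoxybenzyl) group is cis to the ester. Addition of F5 to 15 (toluene, rt to 50 °C) through a chair transition state would give the homoallylic alcohol F6 with the same C7/C8 relative configuration as 20; its facial selectivity towards C9 is expected to be lower than that of the aldol, so the 7,8-bis-epi diastereomer would have to be separated. Esterification as in step 14 would give the 2-methylbutanoate F7, DDQ (CH2Cl2, pH 7 buffer) would give alcohol F3, and Dess–Martin oxidation would give 23.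

Further compounds
F1 | step 16 | 6-epi (6S,7S,8R,9S) ring-closed C6 carbinol methyl ester | C=C(C(=O)OC)[C@H]1[C@@H](O)/C=C(/CO[Si](C(C)C)(C(C)C)C(C)C)CC/C=C2/CO[Si](C(C)(C)C)(C(C)(C)C)O[C@@H]2[C@@H]1OC(=O)[C@@H](C)CC
F2 | step 16 | 6-epi ring-closed C6 carbinol C12 carboxylic acid | C=C(C(=O)O)[C@H]1[C@@H](O)/C=C(/CO[Si](C(C)C)(C(C)C)C(C)C)CC/C=C2/CO[Si](C(C)(C)C)(C(C)(C)C)O[C@@H]2[C@@H]1OC(=O)[C@@H](C)CC
F3 | step 15 | C6 primary alcohol corresponding to aldehyde 23 | OC[C@H](C(=C)C(=O)OC)[C@@H](OC(=O)[C@@H](C)CC)[C@H]1O[Si](C(C)(C)C)(C(C)(C)C)OC/C1=C/CC/C(CO[Si](C(C)C)(C(C)C)C(C)C)=C\I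
F4 | step 13 | methyl 4-[(4-methoxybenzyl)oxy]but-2-ynoate | COC(=O)C#CCOCc1ccc(OC)cc1
F5 | step 13 | methyl (2Z)-4-[(4-methoxybenzyl)oxy]-2-[(4,4,5,5-tetramethyl-1,3,2-dioxaborolan-2-yl)methyl]but-2-enoate | COC(=O)/C(CB1OC(C)(C)C(C)(C)O1)=C\COCc1ccc(OC)cc1
F6 | step 13 | homoallylic alcohol with C6 as 4-methoxybenzyl ether and C8–OH free | COc1ccc(COC[C@H](C(=C)C(=O)OC)[C@@H](O)[C@H]2O[Si](C(C)(C)C)(C(C)(C)C)OC/C2=C/CC/C(CO[Si](C(C)C)(C(C)C)C(C)C)=C\I)cc1
F7 | step 13 | C8 (2S)-2-methylbutanoate of F6 | COc1ccc(COC[C@H](C(=C)C(=O)OC)[C@@H](OC(=O)[C@@H](C)CC)[C@H]2O[Si](C(C)(C)C)(C(C)(C)C)OC/C2=C/CC/C(CO[Si](C(C)C)(C(C)C)C(C)C)=C\I)cc1
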